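Readings and results are simulated with made-up constants, noise included.

A ratio told me what these flasks were doing: starting material charged over starting material left. The steps thought possible run in one line, from starting material to intermediate A, then B, C and product.

| flask | starting material | temperature | remark | time |
|---|---|---|---|---|
| Tuesday's | 1.1 M | 22 °C | run made earlier |  |
| Friday's | 1.8 M | 39 °C | run made earlier |  |
| maple | 0.80 M | 25 °C |  | 5.0 min |
| birch | 0.80 M | 35 °C |  | 5.0 min |

| run | time / min | product / % | starting material / % | intermediate A / % | intermediate B / % | intermediate C / % |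
|---|---|---|---|---|---|---|
| Tuesday's | 0.500 | 0 | 96 | 6 | 1 | 0 |
| Tuesday's | 0.833 | 0 | 93 | 10 | 0 | 0 |
| Tuesday's | 1.33 | 2 | 86 | 13 | 0 | 3 |
| Tuesday's | 2.00 | 1 | 78 | 20 | 0 | 2 |
| Tuesday's | 4.00 | 2 | 64 | 34 | 0 | 2 |
| Tuesday's | 6.00 | 0 | 50 | 49 | 3 | 0 |
| Friday's | 0.500 | 1 | 64 | 36 | 2 | 0 |
| Friday's | 1.00 | 2 | 42 | 57 | 2 | 1 |
| Friday's | 1.50 | 0 | 24 | 68 | 4 | 1 |
| Friday's | 2.00 | 2 | 16 | 77 | 6 | 3 |
| Friday's | 2.50 | 1 | 13 | 81 | 6 | 3 |
| Friday's | 3.00 | 4 | 10 | 81 | 6 | 5 |

(readings scatter by 1.5 percentage points)

- steps thought possible: starting material -> intermediate A; intermediate A -> intermediate B; intermediate B -> intermediate C; intermediate C -> product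

- which of these there is most of at the end, counted by the starting material in it, maple (starting material / intermediate B / intermediate C / intermediate A)
- which of these there is most of at the end, counted by the starting material in it, birch (starting material / intermediate B / intermediate C / intermediate A)
- amount of the one of these that there is most of at the end, in percent of the starting material charged, maple
- amount of the one of these that there is most of at the end, in percent of the starting material charged, birch

The logarithm of that ratio, divided by time, is a constant k if the decay is first order; the readings of Friday's run gave 0.893 /min at 0.500 min and 0.916 /min at 2.00 min, so I treated the decay as first order. I solved the two ends and joined them, drawing ln k straight in temperature between Tuesday's and Friday's runs: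

Tuesday's run: k = 0.116 /min
Maple: k = 0.166 /min
Birch: k = 0.563 /min

Maple's N = kt is 0.832, the lifetimes elapsed (a Damköhler number), and birch's is 2.81. The fraction of starting material left is S = e^(−N):

Maple: S = 43.5%
Birch: S = 5.99%

Both N exceed 0.693, so I expected intermediate A to lead starting material in maple and in birch, unless the leak beyond A was large. If nothing passed beyond A, A would be 56.5% in maple and 94.0% in birch.

That was the weak link, since Friday's last reading holds 15.0% in B, C and product together. I assumed the leak constant keeps a fixed ratio r to k. Integrating A, taken as 1 − S, then gives the leaked fraction approximately as D = r(N − 1 + e^(−N)). Friday's N of 2.75 gives a read r of 0.0827, so: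

Maple: D = 2.21%, A = 54.3%
Birch: D = 15.5%, A = 78.5%

The forecast gave intermediate A at 55% in maple and intermediate A at 79% in birch, reasoning that “Friday's decay flattens near 7–10%, which suggests A reverts”. My line has no reversal, and it leaves 5.99% starting material in birch against the forecast's 9%.

The flasks gave intermediate A at 53.5% in maple, with starting material at 44.9%, and intermediate A at 81.9% in birch, with starting material at 6.24%.

    starting material → intermediate A (k = 0.160 /min, Ea = 95.0 kJ/mol)
    intermediate A → intermediate B (k = 0.0100 /min, Ea = 103 kJ/mol)
    intermediate B → intermediate C (k = 0.140 /min, Ea = 81.0 kJ/mol)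
    intermediate C → product (k = 0.110 /min, Ea = 96.0 kJ/mol)
    (constants at 25 °C)

Maple's N of 0.832 stood above 0.693. The same flask read at 2.0 min has N = 0.333, less than 0.693. The reckoning gives S = 71.7% and A = 27.9% there. That flask held starting material in the lead at 72.6%, with intermediate A at 27.1%.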